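Its constants come from no measurement, and the outcome is calculated.

30.0% of maple's charge is the solubility of starting material, so I reckoned with what stays behind as solid and not with what is made.

the same everywhere: coupling partner 0.0400 M; free catalyst 35 µM; time 30 s

|  | solid substrate |
|---|---|
| maple | 0.050 M |
| larch | 0.080 M |
| ash | 0.12 M |
| elm | 0.15 M |
| birch | 0.25 M |

* [target] at the end for maple, larch, ash, elm, birch, in this order
* the course of these numbers from the first flask to the last (falls all the way / rises, then falls / rises all the way / hardly changes / falls, then rises)

- in percentages every species weighs as the solid substrate in it: one self-condensation product counts as two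
- a doubled species enters its step squared and goes two at a time
- as a solid, counted per litre of solution: solid substrate
- at the start none of the solid substrate is in solution
- "hardly changes" means that all values lie within two and a half points (for a concentration: within two and a half percent of the largest)
- run time (maple): 30 s

    coupling partner + catalyst intermediate B ⇌ catalyst intermediate C (K1 = 22 M⁻¹, k1 = 79600 M⁻¹ s⁻¹)
    catalyst intermediate C → free catalyst + target (k2 = 39.7 s⁻¹)
    catalyst intermediate A → catalyst intermediate B (k3 = 56.5 s⁻¹)
    2 starting material → self-condensation product (k4 = 0.958 M⁻¹ s⁻¹)
    starting material + free catalyst ⇌ catalyst intermediate A (K5 = 25 M⁻¹, k5 = 1220 M⁻¹ s⁻¹)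
    solid substrate ⇌ starting material, rate k6*(cs6 - [starting material]) while solid is left; crystals form when [starting material] > cs6 (cs6 = 15 mM, k6 = 0.240 s⁻¹)

1. Dissolved starting material rises on a time of 4.17 s, shorter than the run, so I treated it as standing at a level after that rise.

2. I set starting material at its solubility and coupling partner at its charge, and let each form of the catalyst pass the same flow. That gave a turnover frequency of 5.76 s⁻¹ per catalyst.

3. The level lies where dissolving equals self-condensation plus this catalytic flow. For maple that was 25.7% of the charge.

4. By my reckoning a flask loses 0.0262 M of solid by the end. I called this the draw: the level plus the steady dissolving counted from the end of the rise.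

5. Maple and larch differ in their charge, and the charge stands in none of these terms while solid lasts. So I gave them the same draw, with 47.6% of maple's solid left and 67.2% of larch's.

6. Because the draw is smaller than the smallest charge, I expected solid to stand through the run in each flask. I therefore committed to one value across the row, 0.00521 M of target.

The forecast gave 0.005 M, 0.005 M, 0.005 M, 0.005 M and 0.005 M, below my value, with the course "hardly changes", since “the dissolution rate does not depend on how much solid is present”.

The flasks gave 0.00496 M, 0.00496 M, 0.00496 M, 0.00496 M and 0.00496 M: hardly changes.

In maple, half of the dissolving up to the end was done by 7.01 s, earlier than the 16.3 s for half of the passage from catalyst intermediate A to catalyst intermediate B. Starting material then stood at 25.5% of maple's charge at 15.0 s and 25.8% at 30.0 s. Maple kept 48.4% of its solid against my 47.6%, and larch, against my 67.2%, kept 67.7%.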